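**Assumption:** the target SMILES contains no stereocentre and no stereogenic double bond, so Hansfordiol B is achiral and the route needs no stereocontrol.

**Retrosynthetic overview** (side chain numbered C1' at the benzylic carbon to C17' at the methyl; ketone at C16')
1. The only ring is the resorcinol ring, bought intact as 3,5-dimethoxybenzyl chloride 1; no ring is formed in the route.
2. Disconnection C1'–C2': 1 and 1,12-dibromododecane 2 give, through benzylic Grignard reagent 3, the C13 bromide 4 (normal polarity).
3. Key disconnection C13'–C14': bromide 4 (electrophilic carbon) is joined to 1-methylcyclopropan-1-ol 5, which acts as the homoenolate (d3 synthon) of butanone; the β-carbon of a ketone is normally electrophilic, so this is a reversed-polarity coupling. It gives ketone 6 directly, with no carbonyl masking.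
4. O-Demethylation of 6 gives the target 7.

**Step 1**
Reactants: 1 3,5-dimethoxybenzyl chloride; 2 1,12-dibromododecane (3 equiv, excess recovered)
Product: 4 1-(13-bromotridecyl)-3,5-dimethoxybenzene, via 3,5-dimethoxybenzylmagnesium chloride 3 (not isolated)
Conditions: Mg turnings (I2 crystal), Et2O, 0 °C to rt, slow addition of 1; then added to 2, Li2CuCl4 (3 mol%), THF, −10 °C to rt
Reagents that add atoms: magnesium, [Mg] (held in intermediate 3 only; no atom of it stays in 4)
Why: Copper-catalysed Grignard–alkyl bromide cross-coupling (Kochi-type Li2CuCl4 coupling), in which the benzylic Grignard reagent 3 displaces one bromide of 2 through an alkylcuprate and the threefold excess of 2 holds the reaction at mono-substitution; no stereocentre is formed.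

**Step 2**
Reactants: 4 1-(13-bromotridecyl)-3,5-dimethoxybenzene; 5 1-methylcyclopropan-1-ol (2 equiv)
Product: 6 17-(3,5-dimethoxyphenyl)heptadecan-2-one
Conditions: Ni(cod)2 (10 mol%), 4,4'-di-tert-butyl-2,2'-bipyridine (12 mol%), K3PO4 (2 equiv), DMA, 40 °C, argon
Reagents that add atoms: none
Why: Proposed new method: under base the cyclopropanol binds nickel as its alkoxide, and strain-driven β-carbon elimination (about 27 kcal/mol of ring strain, the two ring bonds to the carbinol carbon being equivalent) gives a nickel-bound 3-oxobutyl group, the homoenolate of butanone; monovalent nickel abstracts bromine from 4 to give the primary alkyl radical, which is captured at nickel, and reductive elimination from trivalent nickel forms the C13'–C14' bond between two carbons that are both electrophilic in their normal reactivity; the closest known reaction types are the nickel-catalysed β-alkylation of cyclopropanol-derived homoenolates with redox-active N-acyloxyphthalimide esters, the copper-catalysed ring-opening alkylation of cyclopropanols with activated alkyl halides, and the nickel-catalysed alkyl–alkyl cross-coupling of unactivated primary alkyl bromides (overall a ring-opening cyclopropanol cross-coupling); no stereocentre is formed.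

**Step 3**
Reactants: 6 17-(3,5-dimethoxyphenyl)heptadecan-2-one
Product: 7 Hansfordiol B, 17-(3,5-dihydroxyphenyl)heptadecan-2-one
Conditions: BBr3 (4 equiv), CH2Cl2, −78 °C to rt; then MeOH, H2O, 0 °C
Reagents that add atoms: none
Why: Lewis-acid aryl methyl ether cleavage (BBr3 O-demethylation), in which boron binds each methoxy oxygen and bromide removes the methyl group by SN2 attack, while the ketone is only reversibly complexed (hence the extra equivalent) and is released on aqueous work-up; no stereocentre is present.

**Compound list**
1 | 3,5-dimethoxybenzyl chloride (1-(chloromethyl)-3,5-dimethoxybenzene) | COc1cc(CCl)cc(OC)c1 | starting material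
2 | 1,12-dibromododecane | BrCCCCCCCCCCCCBr | starting material
3 | 3,5-dimethoxybenzylmagnesium chloride | COc1cc(C[Mg]Cl)cc(OC)c1 | intermediate
4 | 1-(13-bromotridecyl)-3,5-dimethoxybenzene | COc1cc(CCCCCCCCCCCCCBr)cc(OC)c1 | intermediate
5 | 1-methylcyclopropan-1-ol | CC1(O)CC1 | starting material
6 | 17-(3,5-dimethoxyphenyl)heptadecan-2-one | CC(=O)CCCCCCCCCCCCCCCc1cc(OC)cc(OC)c1 | intermediate
7 | Hansfordiol B, 17-(3,5-dihydroxyphenyl)heptadecan-2-one (5-(16-oxoheptadecyl)benzene-1,3-diol), achiral | CC(=O)CCCCCCCCCCCCCCCc1cc(O)cc(O)c1 | target

**Total step count:** 3. **Longest linear sequence:** 3 steps (1 or 2 to 4 to 6 to 7).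

**Steps most likely to fail, with fallbacks**

Step 2 (highest risk). The nickel homoenolate may undergo β-hydride elimination to the enone or be protonated to the simple ketone, and bromide 4 may be reduced or eliminated instead of coupled. The fallback sets out from 4 and comes back at 6, replacing catalytic C–C cleavage by a stoichiometric, carbonyl-masked homoenolate. Commercial 2-(2-bromoethyl)-2-methyl-1,3-dioxolane (CC1(CCBr)OCCO1) is converted with Mg turnings in THF at 20–25 °C into [2-(2-methyl-1,3-dioxolan-2-yl)ethyl]magnesium bromide F1. Coupling of F1 with 4 under Li2CuCl4 (3 mol%) in THF at −10 °C to rt gives 2-[15-(3,5-dimethoxyphenyl)pentadecyl]-2-methyl-1,3-dioxolane F2. Brief treatment with 1 M HCl in THF at rt removes the ketal and gives 6.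

Step 1. The benzylic Grignard reagent may homocouple (Wurtz) and 2 may be alkylated at both ends. The fallback sets out from 2 and comes back at 4, building the benzylic bond by olefination instead. Compound 2 (3 equiv) and triphenylphosphine in toluene at reflux give (12-bromododecyl)triphenylphosphonium bromide F3. NaN(SiMe3)2 in THF at −78 °C gives the ylide (12-bromododecylidene)triphenylphosphorane F4, which is trapped at once with commercial 3,5-dimethoxybenzaldehyde (COc1cc(C=O)cc(OC)c1) in a Wittig olefination. This gives 1-[(1Z)-13-bromotridec-1-en-1-yl]-3,5-dimethoxybenzene F5 (Z major; the E/Z ratio does not matter). Hydrogenation (H2 1 atm, 5% Pt/C, EtOAc, rt) saturates the styrene double bond without cleaving the C–Br bond and gives 4.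

Step 3. BBr3 may give Lewis-acid aldol condensation of the methyl ketone or incomplete ether cleavage. The fallback sets out from 2 and comes back at 7, changing the phenol protecting group so that the last step is a neutral hydrogenolysis. Commercial 3,5-bis(benzyloxy)benzyl bromide (BrCc1cc(OCc2ccccc2)cc(OCc2ccccc2)c1) is added slowly to Mg turnings in Et2O at 0 °C to give [3,5-bis(benzyloxy)benzyl]magnesium bromide F6. Coupling of F6 with 2 (3 equiv) under Li2CuCl4 (3 mol%) in THF gives 1,3-bis(benzyloxy)-5-(13-bromotridecyl)benzene F7. Coupling of F7 with 5 under the conditions of step 2 gives 17-[3,5-bis(benzyloxy)phenyl]heptadecan-2-one F8. Hydrogenolysis (H2 1 atm, Pd/C, EtOAc/EtOH, rt) removes both benzyl groups without reducing the ketone and gives 7.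

**Further compounds**
F1 | step 2 | [2-(2-methyl-1,3-dioxolan-2-yl)ethyl]magnesium bromide | CC1(CC[Mg]Br)OCCO1
F2 | step 2 | 2-[15-(3,5-dimethoxyphenyl)pentadecyl]-2-methyl-1,3-dioxolane | COc1cc(CCCCCCCCCCCCCCCC2(C)OCCO2)cc(OC)c1
F3 | step 1 | (12-bromododecyl)triphenylphosphonium bromide | [Br-].BrCCCCCCCCCCCC[P+](c1ccccc1)(c1ccccc1)c1ccccc1
F4 | step 1 | (12-bromododecylidene)triphenylphosphorane | BrCCCCCCCCCCCC=P(c1ccccc1)(c1ccccc1)c1ccccc1
F5 | step 1 | 1-[(1Z)-13-bromotridec-1-en-1-yl]-3,5-dimethoxybenzene | COc1cc(/C=C\CCCCCCCCCCCBr)cc(OC)c1
F6 | step 3 | [3,5-bis(benzyloxy)benzyl]magnesium bromide | Br[Mg]Cc1cc(OCc2ccccc2)cc(OCc2ccccc2)c1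
F7 | step 3 | 1,3-bis(benzyloxy)-5-(13-bromotridecyl)benzene | BrCCCCCCCCCCCCCc1cc(OCc2ccccc2)cc(OCc2ccccc2)c1
F8 | step 3 | 17-[3,5-bis(benzyloxy)phenyl]heptadecan-2-one | CC(=O)CCCCCCCCCCCCCCCc1cc(OCc2ccccc2)cc(OCc2ccccc2)c1
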